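**Ret­ro­syn­thet­ic overview**
- The target comes from its tri-O-methyl ether by one global BBr3 demethylation.
- Key C–C disconnection: C4–C4a of the isocoumarin. C4 is delivered as an α-keto rhodium carbenoid (an enolonium equivalent, from an α-keto sulfoxonium ylide) to the ortho C–H carbon of a 2-aryloxy-4-methoxybenzoic acid, and the same operation closes the lactone.
- Diaryl ether: Ullmann condensation of 2-bromo-4-methoxybenzoic acid with 2,4-dimethoxy-6-pentylphenol.
- The phenol comes from olivetol dimethyl ether by Vilsmeier formylation and Baeyer–Villiger oxidation.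
- Ring order: both benzene rings are bought; the pyranone ring is the only ring made, in the key step.

Assumption: the target has no stereocentre and no configurationally stable axis, so there is no enantiomer to select and the route delivers the single compound drawn.

**Route**

Step 1
Reactants: 1 1,3-dimethoxy-5-pentylbenzene (olivetol dimethyl ether)
Product: 3 2,4-dimethoxy-6-pentylbenzaldehyde, via aryl iminium chloride 2 (not isolated)
Conditions: POCl3 (1.3 equiv), DMF, 0 → 70 °C; then ice/H2O
Reagents that add atoms: N,N-dimethylformamide, CN(C)C=O (formyl CH); water, O (aldehyde oxygen)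
Why: Vilsmeier–Haack formylation attacks the position para to one OMe and ortho to the other in preference to the more hindered carbon between the two OMe groups, and the minor isomer is removed by chromatography.

Step 2
Reactants: 3 2,4-dimethoxy-6-pentylbenzaldehyde
Product: 5 2,4-dimethoxy-6-pentylphenol, via aryl formate 4 (not isolated)
Conditions: mCPBA (1.3 equiv), CH2Cl2, 0 °C → rt; aq Na2SO3 wash; then K2CO3 (cat.), MeOH, rt, N2
Reagents that add atoms: mCPBA, O=C(OO)c1cccc(Cl)c1
Why: Baeyer–Villiger (Dakin-type) oxidation in which the electron-rich aryl group migrates in preference to hydrogen, followed by base-catalysed methanolysis of the formate after the peracid has been destroyed.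

Step 3
Reactants: 5 2,4-dimethoxy-6-pentylphenol; 6 2-bromo-4-methoxybenzoic acid
Product: 7 2-(2,4-dimethoxy-6-pentylphenoxy)-4-methoxybenzoic acid
Conditions: Cu powder (10 mol %), Cu2O (5 mol %), K2CO3 (2.5 equiv), pyridine (0.5 equiv), DMF, 120 °C, Ar; then aq HCl
Reagents that add atoms: none
Why: Ullmann condensation in which the ortho-carboxylate assists copper insertion into the C–Br bond and the electron-rich phenoxide is a good partner despite its two ortho substituents.

Step 4
Reactants: 8 trimethylsulfoxonium iodide; 9 hexanoyl chloride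
Product: 11 1-[dimethyl(oxo)-λ6-sulfanylidene]heptan-2-one, via dimethylsulfoxonium methylide 10 (not isolated)
Conditions: 8 (3 equiv), KOt-Bu (3 equiv), THF, reflux, 2 h; then 9 (1 equiv), 0 °C → rt
Reagents that add atoms: none
Why: C-acylation of the Corey–Chaykovsky ylide by the acid chloride, with a second equivalent of the ylide deprotonating the acylsulfoxonium salt to give the stabilised, bench-stable keto ylide.

Step 5
Reactants: 7 2-(2,4-dimethoxy-6-pentylphenoxy)-4-methoxybenzoic acid; 11 1-[dimethyl(oxo)-λ6-sulfanylidene]heptan-2-one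
Product: 13 8-(2,4-dimethoxy-6-pentylphenoxy)-6-methoxy-3-pentyl-1H-isochromen-1-one, via keto acid 12 (not isolated)
Conditions: [Cp*RhCl2]2 (4 mol %), AgSbF6 (16 mol %), NaOAc (30 mol %), 11 (1.5 equiv), CF3CH2OH, 80 °C; then TsOH·H2O (20 mol %), 80 °C
Reagents that add atoms: none
Why: Carboxylate-directed C–H metalation by the cationic trivalent rhodium catalyst at the only free ortho position of 7 gives a nucleophilic aryl–rhodium carbon that migrates onto the α-keto rhodium carbenoid formed from 11 with loss of DMSO, so the ketone α-carbon, normally an enolate nucleophile, reacts as an enolonium (α-acyl cation) equivalent; protodemetalation to 12 and acid-promoted enol-lactonisation then close the pyranone ring (C–H acylmethylation/annulation with a sulfoxonium ylide), and no stereocentre is formed.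

Step 6
Reactants: 13 8-(2,4-dimethoxy-6-pentylphenoxy)-6-methoxy-3-pentyl-1H-isochromen-1-one
Product: 15 8-(2,4-dihydroxy-6-pentylphenoxy)-6-hydroxy-3-pentyl-1H-isochromen-1-one, via tris(dibromoboryl) ether 14 (not isolated)
Conditions: BBr3 (8 equiv), CH2Cl2, −78 °C → rt; then H2O, 0 °C
Reagents that add atoms: none
Why: Lewis-acid cleavage of the three aryl methyl ethers (BBr3 demethylation), which leaves the diaryl ether and the isocoumarin lactone intact, followed by hydrolysis of the aryl borates.

**Compound list**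

1 | 1,3-dimethoxy-5-pentylbenzene (olivetol dimethyl ether) | CCCCCc1cc(OC)cc(OC)c1 | starting material
2 | N-[(2,4-dimethoxy-6-pentylphenyl)methylidene]-N-methylmethanaminium chloride | CCCCCc1cc(OC)cc(OC)c1C=[N+](C)C.[Cl-] | intermediate
3 | 2,4-dimethoxy-6-pentylbenzaldehyde | CCCCCc1cc(OC)cc(OC)c1C=O | intermediate
4 | 2,4-dimethoxy-6-pentylphenyl formate | CCCCCc1cc(OC)cc(OC)c1OC=O | intermediate
5 | 2,4-dimethoxy-6-pentylphenol | CCCCCc1cc(OC)cc(OC)c1O | intermediate
6 | 2-bromo-4-methoxybenzoic acid | COc1ccc(C(=O)O)c(Br)c1 | starting material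
7 | 2-(2,4-dimethoxy-6-pentylphenoxy)-4-methoxybenzoic acid | CCCCCc1cc(OC)cc(OC)c1Oc1cc(OC)ccc1C(=O)O | intermediate
8 | trimethylsulfoxonium iodide | C[S+](C)(C)=O.[I-] | starting material
9 | hexanoyl chloride | CCCCCC(=O)Cl | starting material
10 | dimethylsulfoxonium methylide | C=S(C)(C)=O | intermediate
11 | 1-[dimethyl(oxo)-λ6-sulfanylidene]heptan-2-one | CCCCCC(=O)C=S(C)(C)=O | intermediate
12 | 2-(2,4-dimethoxy-6-pentylphenoxy)-4-methoxy-6-(2-oxoheptyl)benzoic acid | CCCCCC(=O)Cc1cc(OC)cc(Oc2c(OC)cc(OC)cc2CCCCC)c1C(=O)O | intermediate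
13 | 8-(2,4-dimethoxy-6-pentylphenoxy)-6-methoxy-3-pentyl-1H-isochromen-1-one | CCCCCc1cc2cc(OC)cc(Oc3c(OC)cc(OC)cc3CCCCC)c2c(=O)o1 | intermediate
14 | 8-[2,4-bis(dibromoboryloxy)-6-pentylphenoxy]-6-(dibromoboryloxy)-3-pentyl-1H-isochromen-1-one | CCCCCc1cc2cc(OB(Br)Br)cc(Oc3c(OB(Br)Br)cc(OB(Br)Br)cc3CCCCC)c2c(=O)o1 | intermediate
15 | 8-(2,4-dihydroxy-6-pentylphenoxy)-6-hydroxy-3-pentyl-1H-isochromen-1-one | CCCCCc1cc2cc(O)cc(Oc3c(O)cc(O)cc3CCCCC)c2c(=O)o1 | target

**Summary**

Total step count: 6. Longest linear sequence: 5 steps (1 → 3 → 5 → 7 → 13 → 15). Step 4 is a one-step side branch.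

Steps most likely to fail, each with a fallback:

- **Step 5 (key annulation).** The free acid may protonate the ylide and be O-alkylated instead of undergoing C–H insertion, and the substrate is hindered and carries a very electron-rich ring B. The fallback sets out from 7 and returns at 13. Treating 7 with s-BuLi/TMEDA (2.2 equiv, THF, −78 °C) gives the carboxylate-directed ortho-lithio species lithium 2-(2,4-dimethoxy-6-pentylphenoxy)-6-lithio-4-methoxybenzoate F1. Quenching with I2 gives 2-(2,4-dimethoxy-6-pentylphenoxy)-6-iodo-4-methoxybenzoic acid F2; this avoids an electrophilic iodinating agent that would attack ring B. Coupling with hept-1-yne (Pd(PPh3)4, ZnCl2, Et3N, DMF, 100 °C) gives 2-(2,4-dimethoxy-6-pentylphenoxy)-6-(hept-1-yn-1-yl)-4-methoxybenzoic acid F3, which cyclises 6-endo-dig in the same flask to 13.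

- **Step 3 (Ullmann condensation).** The phenol is di-ortho-substituted and oxidation-prone, and the bromo acid can undergo protodehalogenation. The fallback sets out from 5 and returns at 7. SNAr of 5 on 2-fluoro-4-methoxybenzaldehyde (K2CO3, DMF, 110 °C; the ortho-formyl group activates the fluoride) gives 2-(2,4-dimethoxy-6-pentylphenoxy)-4-methoxybenzaldehyde F4. Pinnick oxidation (NaClO2, NaH2PO4, 2-methyl-2-butene, t-BuOH/H2O) then gives 7.

- **Step 2 (Baeyer–Villiger on a di-ortho-substituted aldehyde).** Migration may be slow, the electron-rich ring can over-oxidise to a quinone, and any regioisomer from step 1 is carried in. The fallback sets out from 1 and returns at 5. NBS (MeCN, 0 °C) gives 1-bromo-2,4-dimethoxy-6-pentylbenzene F5. Bromine–lithium exchange (n-BuLi, THF, −78 °C) gives (2,4-dimethoxy-6-pentylphenyl)lithium F6. Trapping with B(OMe)3 gives dimethyl (2,4-dimethoxy-6-pentylphenyl)boronate F7, which H2O2/NaOH oxidises in the same flask to 5.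

**Further compounds**

F1 | step 5 | lithium 2-(2,4-dimethoxy-6-pentylphenoxy)-6-lithio-4-methoxybenzoate | CCCCCc1cc(OC)cc(OC)c1Oc1cc(OC)cc([Li])c1C(=O)O[Li]
F2 | step 5 | 2-(2,4-dimethoxy-6-pentylphenoxy)-6-iodo-4-methoxybenzoic acid | CCCCCc1cc(OC)cc(OC)c1Oc1cc(OC)cc(I)c1C(=O)O
F3 | step 5 | 2-(2,4-dimethoxy-6-pentylphenoxy)-6-(hept-1-yn-1-yl)-4-methoxybenzoic acid | CCCCCC#Cc1cc(OC)cc(Oc2c(OC)cc(OC)cc2CCCCC)c1C(=O)O
F4 | step 3 | 2-(2,4-dimethoxy-6-pentylphenoxy)-4-methoxybenzaldehyde | CCCCCc1cc(OC)cc(OC)c1Oc1cc(OC)ccc1C=O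
F5 | step 2 | 1-bromo-2,4-dimethoxy-6-pentylbenzene | CCCCCc1cc(OC)cc(OC)c1Br
F6 | step 2 | (2,4-dimethoxy-6-pentylphenyl)lithium | CCCCCc1cc(OC)cc(OC)c1[Li]
F7 | step 2 | dimethyl (2,4-dimethoxy-6-pentylphenyl)boronate | CCCCCc1cc(OC)cc(OC)c1B(OC)OC
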